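The earlier runs and the new flask stem from a simulated flask on assumed constants, noise included.

The substrate opened at 57.0 /d in Wednesday's run, a reading with its scatter, taken from the part of the charge missing from open intermediate and product at the first reading. Saturday's run, with more partner, gave 57.5 /d, so I took the opening as indifferent to c(partner).

| flask | substrate | partner | capture agent | remark | time |
|---|---|---|---|---|---|
| Wednesday's | 0.10 M | 0.14 M | 5 mM | run made earlier |  |
| Saturday's | 0.10 M | 0.22 M | 5 mM | run made earlier |  |
| flask | 0.10 M | 0.100 M | 5.00 mM |  | 6.0 d |

| run | time / d | open intermediate / % | product / % |
|---|---|---|---|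
| Wednesday's | 0.0417 | 86.4 | 4.3 |
| Wednesday's | 0.167 | 78.2 | 20.4 |
| Wednesday's | 0.500 | 53.7 | 42.9 |
| Wednesday's | 1.67 | 19.7 | 76.9 |
| Wednesday's | 5.00 | 3.8 | 93.7 |
| Saturday's | 0.0417 | 85.0 | 5.9 |
| Saturday's | 0.167 | 71.3 | 26.7 |
| Saturday's | 0.500 | 38.3 | 61.3 |
| Saturday's | 1.67 | 6.0 | 89.1 |
| Saturday's | 5.00 | 0 | 96.3 |

(readings scatter by 1 percentage point)

* when, up to 6.0 d, the flask holds most open intermediate
* the amount of open intermediate, in percent of the substrate charged, at that time

I built the flask up one process at a time. With the opening alone, the open intermediate had no peak and simply rose towards the full charge.

Next I added the drain into product. The product slope between the second and third readings of Saturday's run, divided by the mean c(open intermediate) and mean c(partner), gave 10.8 /M/d. Holding c(partner) at the flask's charge of 0.100 M, a pseudo-first-order view, I got a drain of 1.08 /d, far slower than the opening.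

So I solved each end apart, the early rise by the opening and the late fall by the drain, and joined them. The crossing time came to 0.0710 d: the logarithm of the ratio of the two constants over their difference, the moment when inflow equals drain. The height there is the exponential of minus drain times crossing time.

Last came the capture agent. I charged the gap in the balance at the second readings, averaged over both runs and scaled to the crossing time, to it, which cost 0.72 percentage points.

| Counted | Peak time | Peak height |
|---|---|---|
| opening | none | 100% |
| plus drain | 0.0710 d | 92.6% |
| plus capture | 0.0710 d | 91.9% |

The forecast gave 92% at 0.072 d, a little later than my time, and it too explained the gap in the balance, “probably because the capture agent takes up some intermediate”.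

The flask peaked at 92.2% at 0.0725 d.

    partner + open intermediate → product (k = 0.440 /M/h)
    substrate → open intermediate (k = 2.30 /h)
    open intermediate + capture agent → trapped intermediate (k = 0.860 /M/h)

In the flask, trapped intermediate stood at 0.518% at that time, and the capture step barely moved the time of the peak. For the neighbouring flask with 0.25 M of partner, the other charges as in the flask, the drain comes to 2.69 /d, the crossing time to 0.0562 d and the height there, before any charge for capture, to 86.0%; that neighbouring flask's peak stood at 85.7%.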